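**Remark (assumptions).** The target is read as (4R,5S)-4,5-dihydroxy-5-[(14E)-heptadec-14-en-1-yl]cyclohex-2-en-1-one, with the two hydroxyls cis. Ring carbons keep the numbering of quinic acid throughout (quinic C1–C6 = target C1–C6); β is the face of the 1-, 3- and 4-hydroxyls of quinic acid, α the other face; primed locants count side-chain carbons from the ring. Hex-5-enylmagnesium bromide (THF solution) and (E)-tetradec-11-en-1-ol (pheromone alcohol) are taken as purchased.

**Retrosynthetic overview**
1. The carbocycle is not built: C1–C6 of (−)-quinic acid become C1–C6 of the target (C1(OH)CO2H → C1=O; O3 → leaving group for C2=C3; C4–OH kept; C5 → ketone → tertiary carbinol).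
2. Last disconnection: C2=C3 by E1cB opening of the 3,4-dioxolane. This temporary ring and the 1,5-lactone are closed in step 1; the lactone is opened in step 2, the dioxolane in step 9.
3. Key disconnection: the C4'–C5' bond of the side chain, made by anodic cross-coupling (mixed Kolbe electrolysis) of ring diacid 11 with (E)-tetradec-11-enoic acid 14; the same electrolysis unveils the C1 ketone from quinic acid's own α-hydroxy-acid carbon.
4. Enabling feature: C1'–C13' is an unbranched, heteroatom-free polymethylene tether between the quaternary ring carbon C5 and the C14'=C15' olefin. Both carbons of the bond are primary CH2 (four atoms from the ring, nine from the olefin), so their radicals are unstabilised and have nothing to cyclise onto; ring C1 is a tertiary α-hydroxy-acid carbon.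
5. C5 is set earlier by organocerium addition of a hex-5-enyl unit to the 5-ketone, anti to the dioxolane; the vinyl end is then cut back to the carboxyl group needed for the electrolysis.

Key step: step 8

**Step 1**
Reactants: 1 (−)-quinic acid
Product: 3 quinide acetonide (3,4-O-isopropylidene-1,5-quinide), via acetonide acid 2 (not isolated)
Conditions: 2,2-dimethoxypropane, TsOH·H2O (cat.), acetone, reflux; Et3N quench
Reagents that add atoms: 2,2-dimethoxypropane, COC(C)(C)OC
Why: Acid-catalysed transacetalisation takes the only cis-vicinal diol (O3/O4) into the dioxolane and the carboxyl group then lactonises onto the cis-disposed 5-OH (Fischer lactonisation), no stereocentre being touched.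

**Step 2**
Reactants: 3 quinide acetonide
Product: 4 methyl 3,4-O-isopropylidenequinate
Conditions: NaOMe (cat.), MeOH, 0 °C; AcOH quench
Reagents that add atoms: methanol, CO
Why: Methoxide transesterification opens the strained bridged lactone and frees the secondary 5-OH as the only oxidisable alcohol, the stereocentres staying as they are.

**Step 3**
Reactants: 4 methyl 3,4-O-isopropylidenequinate
Product: 5 methyl 3,4-O-isopropylidene-5-dehydroquinate (5-ketone)
Conditions: Dess–Martin periodinane, NaHCO3, CH2Cl2, 0 °C to rt; used crude
Reagents that add atoms: none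
Why: Dess–Martin oxidation of the single secondary alcohol (the 1-OH is tertiary) under buffered neutral conditions that should avoid β-elimination of the 1-OH or of O3.

**Step 4**
Reactants: 5 methyl 3,4-O-isopropylidene-5-dehydroquinate; 6 hex-5-enylmagnesium bromide
Product: 7 methyl 5-C-(hex-5-en-1-yl)-3,4-O-isopropylidene-5-epi-quinate (5-OH β, chain α)
Conditions: 6 (3.5 equiv), anhydrous CeCl3, THF, −78 °C; sat. NH4Cl
Reagents that add atoms: none
Why: Organocerium 1,2-addition should take the ketone in preference to the hindered α-alkoxido ester and without enolisation, and C5 is set by attack on the α face, anti to the cis-fused dioxolane oxygen on C4 and to the axial 1-O/3-O pair, so that the new 5-OH is β and cis to O4.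

**Step 5**
Reactants: 7 methyl 5-C-(hex-5-en-1-yl)-3,4-O-isopropylidene-5-epi-quinate
Product: 10 methyl 5-C-(4-carboxybutyl)-3,4-O-isopropylidene-5-epi-quinate, via ozonide 8 (not isolated), via aldehyde 9 (not isolated)
Conditions: O3, CH2Cl2, −78 °C; Me2S; then NaClO2, NaH2PO4, 2-methylbut-2-ene, t-BuOH/H2O, 0 °C
Reagents that add atoms: ozone, O=[O+][O-]; sodium chlorite, [Na+].[O-]Cl=O
Why: Ozonolysis of the only C=C followed by Pinnick oxidation turns the vinyl terminus into a carboxyl group one carbon shorter, both operations being mild enough for the dioxolane, the ester and the two tertiary alcohols.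

**Step 6**
Reactants: 10 methyl 5-C-(4-carboxybutyl)-3,4-O-isopropylidene-5-epi-quinate
Product: 11 5-C-(4-carboxybutyl)-3,4-O-isopropylidene-5-epi-quinic acid (diacid)
Conditions: LiOH, THF/H2O, 0 °C to rt; 1 M HCl to pH 3 at 0 °C
Reagents that add atoms: lithium hydroxide, [Li+].[OH-]
Why: Saponification of the α-hydroxy methyl ester; the β 5-OH and the α carboxyl group at C1 are trans, so no lactone can form again, and the brief cold acidification should spare the dioxolane.

**Step 7**
Reactants: 12 (E)-tetradec-11-en-1-ol
Product: 14 (E)-tetradec-11-enoic acid, via aldehyde 13 (not isolated)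
Conditions: TEMPO (cat.), PhI(OAc)2, MeCN/H2O, rt
Reagents that add atoms: water, O
Why: Oxoammonium (TEMPO) oxidation of the primary alcohol through the aldehyde hydrate to the acid, which leaves the isolated E olefin untouched.

**Step 8**
Reactants: 11 5-C-(4-carboxybutyl)-3,4-O-isopropylidene-5-epi-quinic acid; 14 (E)-tetradec-11-enoic acid
Product: 16 (3R,4R,5S)-5-[(14E)-heptadec-14-en-1-yl]-5-hydroxy-3,4-(isopropylidenedioxy)cyclohexan-1-one, via keto acid 15 (not isolated)
Conditions: 11 (1 equiv), 14 (6 equiv), KOH (5 mol % of CO2H), MeOH, Pt anode and cathode, undivided cell, constant current (ca. 0.25 A cm−2), 10–15 °C; stopped while still weakly acidic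
Reagents that add atoms: none
Why: Mixed Kolbe electrolysis: the two alkanoate groups are discharged at the platinum anode, lose CO2 and give the primary radicals ring–(CH2)3CH2• and •CH2(CH2)8CH=CHEt, which combine in the anode layer to the C4'–C5' bond, the excess of 14 making capture of the ring radical by the tridecenyl radical its statistically dominant fate (the surplus ends as an apolar C26 diene that is removed on silica). In the same electrolysis the tertiary α-hydroxy carboxylate at C1, the most acidic and most easily oxidised site, undergoes two-electron oxidative decarboxylation (Hofer–Moest pathway, the α-hydroxyalkyl radical being oxidised at once to the protonated ketone), so keto acid 15 is the expected intermediate and 16 the product. The closest known reaction types are the mixed Kolbe coupling of unsaturated fatty acids with a second alkanoic acid (olefinic hydrocarbon pheromones; 4-oxo acids such as levulinic acid also couple) and the anodic conversion of α-hydroxy acids into carbonyl compounds. No ring is closed and no stereocentre is formed; C3, C4 and C5 are not adjacent to any radical or cationic site and keep their configuration, and the E olefin, nine carbons from its radical centre, offers no 5- or 6-exo pathway and should not isomerise. The selectivities needed are hetero- over homo-coupling (secured by stoichiometry), radical over cation chemistry at the two unbranched, heteroatom-free primary sites (smooth Pt, high current density, weakly acidic methanol) and cation chemistry at C1 (secured by its α-OH). The intact dioxolane keeps the new ketone from eliminating to an enone that would trap radicals.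

**Step 9**
Reactants: 16 (3R,4R,5S)-5-[(14E)-heptadec-14-en-1-yl]-5-hydroxy-3,4-(isopropylidenedioxy)cyclohexan-1-one
Product: 18 (4R,5S)-4,5-dihydroxy-5-[(14E)-heptadec-14-en-1-yl]cyclohex-2-en-1-one (target), via hemiketal 17 (not isolated)
Conditions: DBU (1.1 equiv), CH2Cl2, −20 to 0 °C; pH 7 phosphate buffer
Reagents that add atoms: none
Why: E1cB β-elimination in which deprotonation at C2 expels the dioxolane oxygen on C3 and the resulting O4 hemiketal loses acetone, a mode known for 3,4-O-isopropylidene cyclohexanones derived from quinic acid; the tertiary 5-OH is the poorer leaving group and C4 and C5 are not touched.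

**Compound list**
1 | (−)-quinic acid, (1S,3R,4S,5R)-1,3,4,5-tetrahydroxycyclohexane-1-carboxylic acid | O=C(O)[C@]1(O)C[C@@H](O)[C@@H](O)[C@H](O)C1 | starting material
2 | 3,4-O-isopropylidenequinic acid (acetonide acid, not isolated) | O=C(O)[C@]1(O)C[C@@H](O2)[C@@H](OC2(C)C)[C@H](O)C1 | intermediate
3 | quinide acetonide: quinic acid 1,5-lactone with O3/O4 as a β-face isopropylidene acetal, 1-OH free | O=C2[C@]1(O)C[C@@H](O3)[C@@H](OC3(C)C)[C@H](O2)C1 | intermediate
4 | methyl 3,4-O-isopropylidenequinate (1-OH β, CO2Me α, 5-OH α) | COC(=O)[C@]1(O)C[C@@H](O2)[C@@H](OC2(C)C)[C@H](O)C1 | intermediate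
5 | methyl 3,4-O-isopropylidene-5-dehydroquinate (5-ketone) | COC(=O)[C@]1(O)C[C@@H](O2)[C@@H](OC2(C)C)C(=O)C1 | intermediate
6 | hex-5-enylmagnesium bromide | C=CCCCC[Mg]Br | starting material
7 | methyl 5-C-(hex-5-en-1-yl)-3,4-O-isopropylidene-5-epi-quinate (5-OH β, cis to O3/O4; hexenyl α) | COC(=O)[C@]1(O)C[C@@H](O2)[C@@H](OC2(C)C)[C@](O)(CCCCC=C)C1 | intermediate
8 | 1,2,4-trioxolane (ozonide) of 7, epimers at the trioxolane carbon (not isolated) | COC(=O)[C@]1(O)C[C@@H](O2)[C@@H](OC2(C)C)[C@](O)(CCCCC3OCOO3)C1 | intermediate
9 | methyl 5-C-(5-oxopentyl)-3,4-O-isopropylidene-5-epi-quinate (aldehyde, not isolated) | COC(=O)[C@]1(O)C[C@@H](O2)[C@@H](OC2(C)C)[C@](O)(CCCCC=O)C1 | intermediate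
10 | methyl 5-C-(4-carboxybutyl)-3,4-O-isopropylidene-5-epi-quinate | COC(=O)[C@]1(O)C[C@@H](O2)[C@@H](OC2(C)C)[C@](O)(CCCCC(=O)O)C1 | intermediate
11 | 5-C-(4-carboxybutyl)-3,4-O-isopropylidene-5-epi-quinic acid (diacid) | OC(=O)[C@]1(O)C[C@@H](O2)[C@@H](OC2(C)C)[C@](O)(CCCCC(=O)O)C1 | intermediate
12 | (E)-tetradec-11-en-1-ol | CC/C=C/CCCCCCCCCCO | starting material
13 | (E)-tetradec-11-enal (not isolated) | CC/C=C/CCCCCCCCCC=O | intermediate
14 | (E)-tetradec-11-enoic acid | CC/C=C/CCCCCCCCCC(=O)O | intermediate
15 | (3R,4R,5S)-5-(4-carboxybutyl)-5-hydroxy-3,4-(isopropylidenedioxy)cyclohexan-1-one (keto acid, not isolated) | O=C1C[C@@H](O2)[C@@H](OC2(C)C)[C@](O)(CCCCC(=O)O)C1 | intermediate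
16 | (3R,4R,5S)-5-[(14E)-heptadec-14-en-1-yl]-5-hydroxy-3,4-(isopropylidenedioxy)cyclohexan-1-one | O=C1C[C@@H](O2)[C@@H](OC2(C)C)[C@](O)(CCCCCCCCCCCCC/C=C/CC)C1 | intermediate
17 | (4R,5S)-5-[(14E)-heptadec-14-en-1-yl]-5-hydroxy-4-[(2-hydroxypropan-2-yl)oxy]cyclohex-2-en-1-one (hemiketal, not isolated) | CC/C=C/CCCCCCCCCCCCC[C@]1(O)CC(=O)C=C[C@H]1OC(C)(C)O | intermediate
18 | (4R,5S)-4,5-dihydroxy-5-[(14E)-heptadec-14-en-1-yl]cyclohex-2-en-1-one, cis-diol | CC/C=C/CCCCCCCCCCCCC[C@]1(O)CC(=O)C=C[C@H]1O | target

**Step count.** Total: 9 steps. Longest linear sequence: 8 steps (1–6, 8, 9, from quinic acid); step 7 is a one-step side branch.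

**Steps most likely to fail**

1. Step 8. The two anodic events may not keep pace. Homocoupling and two-electron over-oxidation of the primary radicals (ether or olefin formation) compete with cross-combination. The ketone set free at C1 early in the run may also be lost by base-induced β-elimination in the cathode layer, followed by radical or methoxide addition to the enone. Fallback, setting out from 10 and 14 and coming back at 16: the coupling is changed from anodic radical–radical combination to a nickel-mediated reductive coupling and the ketone is unveiled separately. Acid 10 (C1 still a methyl ester) and acid 14 are each esterified with N-hydroxyphthalimide (DIC, cat. DMAP) to redox-active ester F1 and redox-active ester F2. A nickel/terpyridine-catalysed reductive doubly decarboxylative alkyl–alkyl coupling (electroreductive or Zn-mediated, F2 in excess) would give coupled methyl ester F3. LiOH then gives α-hydroxy acid F4, and Pb(OAc)4 oxidative decarboxylation in benzene/pyridine gives 16.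

2. Step 4. Facial selectivity may be poor (attack syn to the dioxolane), and enolisation with β-elimination of O3 or attack at the ester may compete. Fallback, setting out from 5 and coming back at 7: the C5 oxygen is delivered under hydroxyl direction instead of relying on the face preference of a carbon nucleophile. Wittig methylenation of 5 (salt-free Ph3P=CH2, THF, −78 to 0 °C) gives exocyclic alkene F5. VO(acac)2/t-BuOOH epoxidation directed by the homoallylic β 1-OH gives spiro-epoxide F6 with its oxygen on the β face. CuI-catalysed opening at the epoxide CH2 with pent-4-enylmagnesium bromide gives 7.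

3. Step 9. The product may react further under base: a second β-elimination of the tertiary 5-OH with aromatisation to the alkylhydroquinone, or retro-aldol opening of the β-hydroxy ketone. Fallback, setting out from 16 and coming back at 18: the leaving group is changed so that only a weak base is needed and the last step is neutral. Aqueous TFA at 0 °C removes the acetal to give triol ketone F7. Ac2O/pyridine acetylates the two secondary hydroxyls to diacetate F8, which should lose the 3-acetate with Et3N at 0 °C to give acetyl enone F9. Lipase-catalysed deacetylation at pH 7 then gives 18.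

**Further compounds**
F1 | step 8 | 1,3-dioxoisoindolin-2-yl ester of the side-chain carboxyl of 10 (redox-active ester) | COC(=O)[C@]1(O)C[C@@H](O2)[C@@H](OC2(C)C)[C@](O)(CCCCC(=O)ON3C(=O)c4ccccc4C3=O)C1
F2 | step 8 | 1,3-dioxoisoindolin-2-yl (E)-tetradec-11-enoate (redox-active ester) | CC/C=C/CCCCCCCCCC(=O)ON1C(=O)c2ccccc2C1=O
F3 | step 8 | methyl 5-C-[(14E)-heptadec-14-en-1-yl]-3,4-O-isopropylidene-5-epi-quinate | COC(=O)[C@]1(O)C[C@@H](O2)[C@@H](OC2(C)C)[C@](O)(CCCCCCCCCCCCC/C=C/CC)C1
F4 | step 8 | 5-C-[(14E)-heptadec-14-en-1-yl]-3,4-O-isopropylidene-5-epi-quinic acid | OC(=O)[C@]1(O)C[C@@H](O2)[C@@H](OC2(C)C)[C@](O)(CCCCCCCCCCCCC/C=C/CC)C1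
F5 | step 4 | methyl 5-deoxy-5-methylidene-3,4-O-isopropylidenequinate | COC(=O)[C@]1(O)C[C@@H](O2)[C@@H](OC2(C)C)C(=C)C1
F6 | step 4 | spiro-epoxide of F5, epoxide oxygen β (cis to O4), CH2 α | COC(=O)[C@]1(O)C[C@@H](O2)[C@@H](OC2(C)C)[C@]3(CO3)C1
F7 | step 9 | (3R,4R,5S)-5-[(14E)-heptadec-14-en-1-yl]-3,4,5-trihydroxycyclohexan-1-one | O=C1C[C@@H](O)[C@@H](O)[C@](O)(CCCCCCCCCCCCC/C=C/CC)C1
F8 | step 9 | 3,4-di-O-acetate of F7 | O=C1C[C@@H](OC(C)=O)[C@@H](OC(C)=O)[C@](O)(CCCCCCCCCCCCC/C=C/CC)C1
F9 | step 9 | (4R,5S)-4-acetoxy-5-[(14E)-heptadec-14-en-1-yl]-5-hydroxycyclohex-2-en-1-one | CC/C=C/CCCCCCCCCCCCC[C@]1(O)CC(=O)C=C[C@H]1OC(C)=O
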